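Ring C is cut back to cyclopent-2-en-1-one. Its two trans ring-fusion CH carbons are the enone β- and α-carbons, the neighbouring ring C carbinol carbon is the enone carbonyl, the β-carbon holds the ring B carbinol carbon (as isopropenyl) and the α-carbon the CH2 leading to the spiro carbon. One copper-catalysed asymmetric conjugate addition with Michael trapping of the enolate joins the enone, isopropenylmagnesium bromide and dimethyl methylidenemalonate, fixes both fusion stereocentres and brings in the spiro carbon with both ring A carbonyl carbons. The precursor is therefore just these three simple components; rings B and A follow by radical lactonisation and Claisen–Dieckmann chemistry.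

Key step: step 2

Assumption 1: the ring A trione is written throughout as the enol tautomer of the target SMILES; other enol forms are the same compound.
Assumption 2: whichever antipode of the ferrocenyl diphosphine delivers the 5S centre of 7 is taken; the sense of induction is to be established on the simple conjugate adduct.

Step 1
Reactants: 1 dimethyl malonate; 2 formaldehyde (as paraformaldehyde)
Product: 3 dimethyl 2-methylidenepropanedioate
Conditions: (CH2O)n, Cu(OAc)2·H2O (cat.), KOAc (cat.), AcOH, 100 °C; distilled from the mixture under reduced pressure, kept cold, used the same day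
Reagents that add atoms: none
Why: Knoevenagel condensation of the malonate with formaldehyde and loss of water gives the methylidene malonate, and distilling it straight out of the mixture cracks any oligomer and delivers fresh monomer.

Step 2
Reactants: 4 cyclopent-2-en-1-one; 5 isopropenylmagnesium bromide; 3 dimethyl 2-methylidenepropanedioate
Product: 7 dimethyl 2-{[(1R,5S)-2-oxo-5-(prop-1-en-2-yl)cyclopentyl]methyl}propanedioate, via bromomagnesium enolate 6 (not isolated)
Conditions: CuBr·SMe2 (5 mol%), 1-[2-(diphenylphosphino)ferrocenyl]ethyldicyclohexylphosphine (Josiphos, 6 mol%, the enantiomer that gives (3S)-6), t-BuOMe, −78 °C, 5 (1.15 equiv) added slowly; then 3 (1.05 equiv in THF) added slowly at −78 °C; AcOH quench at −78 °C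
Reagents that add atoms: none
Why: The copper–diphosphine complex transfers the isopropenyl group from magnesium to the enone β-carbon (π-complex, oxidative addition to trivalent copper, reductive elimination) and releases the regiodefined magnesium enolate 6. The enolate then adds through its α-carbon to the unhindered, doubly activated CH2 terminus of 3 (Michael addition), and the malonate anion so formed is protonated on quenching. The closest known reaction type is the catalytic asymmetric conjugate addition of Grignard reagents to cyclic enones with in-situ trapping of the enolate by an electrophile (three-component coupling). No ring is closed. The β-stereocentre (5S) is set by the chiral ligand, and the α-stereocentre (1R) by the neighbouring isopropenyl group, which sends the acceptor to the opposite face; the resulting trans isomer is also the thermodynamic one at this epimerisable centre. The step needs 1,4- over 1,2-addition (copper catalysis, slow Grignard addition at −78 °C), face selectivity (ligand) and a single addition to 3, which should hold because the ketone enolate is far more nucleophilic than the malonate anion it produces and 3 is added slowly as the limiting reagent.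

Step 3
Reactants: 7 dimethyl 2-{[(1R,5S)-2-oxo-5-(prop-1-en-2-yl)cyclopentyl]methyl}propanedioate; 8 methylmagnesium bromide
Product: 9 dimethyl 2-{[(1R,2S,5S)-2-hydroxy-2-methyl-5-(prop-1-en-2-yl)cyclopentyl]methyl}propanedioate
Conditions: 8 (3 equiv), anhydrous CeCl3 (3 equiv), THF, −78 °C; aq. NH4Cl
Reagents that add atoms: none
Why: Grignard-type 1,2-addition of the organocerium reagent to the ketone, in which the first equivalent deprotonates the malonate (shielding the esters as an enolate) and the methyl group should enter anti to the adjacent, now bulky malonylmethyl arm, placing OH cis to that arm (2S); the weakly basic cerium reagent avoids enolisation and leaves the esters untouched at −78 °C.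

Step 4
Reactants: 9 dimethyl 2-{[(1R,2S,5S)-2-hydroxy-2-methyl-5-(prop-1-en-2-yl)cyclopentyl]methyl}propanedioate
Product: 10 dimethyl 2-{[(1R,2S,5S)-2-methyl-5-(prop-1-en-2-yl)-2-[(triethylsilyl)oxy]cyclopentyl]methyl}propanedioate
Conditions: Et3SiOTf (1.3 equiv), 2,6-lutidine (2 equiv), CH2Cl2, −78 → 0 °C
Reagents that add atoms: triethylsilyl trifluoromethanesulfonate, CC[Si](CC)(CC)OS(=O)(=O)C(F)(F)F
Why: Silyl triflate silylation of the tertiary alcohol, which blocks lactonisation of this hydroxyl onto the cis malonate arm (a δ-lactone that could not close ring B) and protects it through the oxidation and base steps.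

Step 5
Reactants: 10 dimethyl 2-{[(1R,2S,5S)-2-methyl-5-(prop-1-en-2-yl)-2-[(triethylsilyl)oxy]cyclopentyl]methyl}propanedioate
Product: 11 methyl (1R,2S,5S,6R,8R)-1,5-dimethyl-9-oxo-5-[(triethylsilyl)oxy]-10-oxatricyclo[6.2.1.0^{2,6}]undecane-8-carboxylate (ring B closed, ring C trans-fused, bridged γ-lactone with its oxygen axial on ring B)
Conditions: Mn(OAc)3·2H2O (2.2 equiv), Cu(OAc)2·H2O (0.2 equiv), KOAc, AcOH, 60 °C
Reagents that add atoms: none
Why: Oxidative free-radical cyclisation with cation capture by an ester: trivalent manganese generates the malonyl radical, which closes 6-endo-trig on the CH2 end of the 1,1-disubstituted alkene through a chair with both ring C bonds equatorial, the tertiary radical is oxidised (divalent copper) to the cation, and only the axial ester carbonyl can reach it, so after demethylation by acetate the new C–O bond is axial and the ester syn to it is marked as the lactone, both new stereocentres being dictated by the existing trans ring fusion.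

Step 6
Reactants: 11 methyl (1R,2S,5S,6R,8R)-1,5-dimethyl-9-oxo-5-[(triethylsilyl)oxy]-10-oxatricyclo[6.2.1.0^{2,6}]undecane-8-carboxylate; 12 5-methylhexane-2,4-dione
Product: 15 (1S,3'S,3a'R,7'R,7a'S)-4,7'-dihydroxy-3',7'-dimethyl-3-(2-methylpropanoyl)-3'-[(triethylsilyl)oxy]-1',2',3',3a',4',6',7',7a'-octahydrospiro[cyclohex-3-ene-1,5'-indene]-2,6-dione, via dilithio diketone dianion 13 (not isolated), via ring-opened triketo ester 14 (not isolated)
Conditions: 12 (3 equiv), lithium diisopropylamide (6 equiv), THF, −78 → 0 °C; 11, −78 °C → rt; then NaOMe, MeOH, 50 °C; 1 M HCl work-up at 0 °C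
Reagents that add atoms: none
Why: Claisen acylation of the terminal carbanion of dianion 13 by the strained, cisoid bridged lactone carbonyl (more electrophilic than the acyclic methyl ester on the same quaternary carbon, and 11 has no acidic hydrogen) opens the lactone to 14, whose doubly activated CH2 then closes the six-membered ring A onto the methyl ester by Dieckmann condensation; because the lactone carbonyl is the one syn to the ring B oxygen, the spiro configuration is inherited from the lactone.

Step 7
Reactants: 15 (1S,3'S,3a'R,7'R,7a'S)-4,7'-dihydroxy-3',7'-dimethyl-3-(2-methylpropanoyl)-3'-[(triethylsilyl)oxy]-1',2',3',3a',4',6',7',7a'-octahydrospiro[cyclohex-3-ene-1,5'-indene]-2,6-dione; 16 1-bromo-3-methylbut-2-ene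
Product: 18 (1S,3'S,3a'R,7'R,7a'S)-4,7'-dihydroxy-3',7'-dimethyl-5,5-bis(3-methylbut-2-en-1-yl)-3-(2-methylpropanoyl)-3'-[(triethylsilyl)oxy]-1',2',3',3a',4',6',7',7a'-octahydrospiro[cyclohex-3-ene-1,5'-indene]-2,6-dione, via mono-prenylated trione 17 (not isolated)
Conditions: 16 (2.5 equiv), NaOMe (3 equiv), MeOH, 0 °C → rt
Reagents that add atoms: none
Why: Twofold C-alkylation of the cyclic β-triketone enolate in a protic medium at the only ring carbon that still carries hydrogen (the CH2 between two ring carbonyls), as in the geminal prenylation of dearomatised acylphloroglucinols; the acyl-bearing carbon is not alkylated and the tertiary alcohol stays protonated.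

Step 8
Reactants: 18 (1S,3'S,3a'R,7'R,7a'S)-4,7'-dihydroxy-3',7'-dimethyl-5,5-bis(3-methylbut-2-en-1-yl)-3-(2-methylpropanoyl)-3'-[(triethylsilyl)oxy]-1',2',3',3a',4',6',7',7a'-octahydrospiro[cyclohex-3-ene-1,5'-indene]-2,6-dione
Product: 19 (1S,3'S,3a'R,7'R,7a'S)-3',4,7'-trihydroxy-3',7'-dimethyl-5,5-bis(3-methylbut-2-en-1-yl)-3-(2-methylpropanoyl)-1',2',3',3a',4',6',7',7a'-octahydrospiro[cyclohex-3-ene-1,5'-indene]-2,6-dione (target)
Conditions: HF·pyridine, THF, 0 °C → rt
Reagents that add atoms: none
Why: Fluoride-mediated desilylation of the tertiary triethylsilyl ether under mildly acidic conditions that should spare the prenyl groups, the enolised triketone and both tertiary alcohols.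

Compound list
1 | dimethyl malonate | COC(=O)CC(=O)OC | starting material
2 | formaldehyde (used as paraformaldehyde) | C=O | starting material
3 | dimethyl 2-methylidenepropanedioate | C=C(C(=O)OC)C(=O)OC | intermediate
4 | cyclopent-2-en-1-one | O=C1C=CCC1 | starting material
5 | isopropenylmagnesium bromide | CC(=C)[Mg]Br | starting material
6 | bromomagnesium (3S)-3-(prop-1-en-2-yl)cyclopent-1-en-1-olate (formed in the flask) | Br[Mg]OC1=C[C@H](CC1)C(C)=C | intermediate
7 | dimethyl 2-{[(1R,5S)-2-oxo-5-(prop-1-en-2-yl)cyclopentyl]methyl}propanedioate (trans) | COC(=O)C(C(=O)OC)C[C@@H]1[C@H](CCC1=O)C(C)=C | intermediate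
8 | methylmagnesium bromide | C[Mg]Br | starting material
9 | dimethyl 2-{[(1R,2S,5S)-2-hydroxy-2-methyl-5-(prop-1-en-2-yl)cyclopentyl]methyl}propanedioate (OH cis to the malonylmethyl arm) | COC(=O)C(C(=O)OC)C[C@@H]1[C@H](CC[C@]1(C)O)C(C)=C | intermediate
10 | dimethyl 2-{[(1R,2S,5S)-2-methyl-5-(prop-1-en-2-yl)-2-[(triethylsilyl)oxy]cyclopentyl]methyl}propanedioate | COC(=O)C(C(=O)OC)C[C@@H]1[C@H](CC[C@]1(C)O[Si](CC)(CC)CC)C(C)=C | intermediate
11 | methyl (1R,2S,5S,6R,8R)-1,5-dimethyl-9-oxo-5-[(triethylsilyl)oxy]-10-oxatricyclo[6.2.1.0^{2,6}]undecane-8-carboxylate | O=C1O[C@]2(C)C[C@@]1(C(=O)OC)C[C@@H]3[C@@H]2CC[C@]3(C)O[Si](CC)(CC)CC | intermediate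
12 | 5-methylhexane-2,4-dione | CC(=O)CC(=O)C(C)C | starting material
13 | dilithio dianion of 5-methylhexane-2,4-dione (formed in the flask) | [Li+].[Li+].[CH2-]C(=O)[CH-]C(=O)C(C)C | intermediate
14 | methyl (3S,3aR,5S,7R,7aS)-7-hydroxy-3,7-dimethyl-5-(6-methyl-3,5-dioxoheptanoyl)-3-[(triethylsilyl)oxy]octahydro-1H-indene-5-carboxylate (formed in the flask) | COC(=O)[C@@]1(C(=O)CC(=O)CC(=O)C(C)C)C[C@@H]2[C@H](CC[C@]2(C)O[Si](CC)(CC)CC)[C@](C)(O)C1 | intermediate
15 | (1S,3'S,3a'R,7'R,7a'S)-4,7'-dihydroxy-3',7'-dimethyl-3-(2-methylpropanoyl)-3'-[(triethylsilyl)oxy]-1',2',3',3a',4',6',7',7a'-octahydrospiro[cyclohex-3-ene-1,5'-indene]-2,6-dione | C1C(=O)[C@@]2(C[C@@H]3[C@H](CC[C@]3(C)O[Si](CC)(CC)CC)[C@](C)(O)C2)C(=O)C(C(=O)C(C)C)=C1O | intermediate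
16 | 1-bromo-3-methylbut-2-ene (prenyl bromide) | CC(C)=CCBr | starting material
17 | mono-prenylated analogue of 15, one 3-methylbut-2-en-1-yl group on ring A carbon 5, that centre enolisable (formed in the flask) | CC(C)=CCC1C(=O)[C@@]2(C[C@@H]3[C@H](CC[C@]3(C)O[Si](CC)(CC)CC)[C@](C)(O)C2)C(=O)C(C(=O)C(C)C)=C1O | intermediate
18 | (1S,3'S,3a'R,7'R,7a'S)-4,7'-dihydroxy-3',7'-dimethyl-5,5-bis(3-methylbut-2-en-1-yl)-3-(2-methylpropanoyl)-3'-[(triethylsilyl)oxy]-1',2',3',3a',4',6',7',7a'-octahydrospiro[cyclohex-3-ene-1,5'-indene]-2,6-dione | CC(C)=CCC1(CC=C(C)C)C(=O)[C@@]2(C[C@@H]3[C@H](CC[C@]3(C)O[Si](CC)(CC)CC)[C@](C)(O)C2)C(=O)C(C(=O)C(C)C)=C1O | intermediate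
19 | (1S,3'S,3a'R,7'R,7a'S)-3',4,7'-trihydroxy-3',7'-dimethyl-5,5-bis(3-methylbut-2-en-1-yl)-3-(2-methylpropanoyl)-1',2',3',3a',4',6',7',7a'-octahydrospiro[cyclohex-3-ene-1,5'-indene]-2,6-dione | CC(C)=CCC1(CC=C(C)C)C(=O)[C@@]2(C[C@@H]3[C@H](CC[C@]3(C)O)[C@](C)(O)C2)C(=O)C(C(=O)C(C)C)=C1O | target

Total step count: 8. Longest linear sequence: 8 steps (1 → 3 → 7 → 9 → 10 → 11 → 15 → 18 → 19).

Steps most likely to fail

Step 2. The chiral copper catalyst may discriminate the enone faces poorly for an α-branched alkenyl Grignard reagent on the flat five-membered enone. In addition, the malonate anion formed in the trapping may start anionic oligomerisation of 3 before all enolate has reacted. The fallback sets out from 4 and 5 and comes back at 7. The same copper-catalysed conjugate addition is run with Me3SiCl present, so the enolate is silylated as it forms and the silyl enol ether trimethyl{[(3S)-3-(prop-1-en-2-yl)cyclopent-1-en-1-yl]oxy}silane F1 is isolated; its enantiomeric purity can be checked there. F1 is then joined to 3 in a separate Mukaiyama–Michael addition (TiCl4, CH2Cl2, −78 °C), where no basic chain-carrying anion exists. Attack anti to the isopropenyl group should again give trans-7.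

Step 5. The cyclised tertiary radical may be diverted to alkene isomers by oxidative elimination, some 5-exo closure may compete, and the silyl ether may be partly lost in warm acetic acid. The fallback sets out from 10 and comes back at 11. Deprotonation and bromination (NaH, N-bromosuccinimide, THF, 0 °C) give dimethyl 2-bromo-2-{[(1R,2S,5S)-2-methyl-5-(prop-1-en-2-yl)-2-[(triethylsilyl)oxy]cyclopentyl]methyl}propanedioate F2. Bromine-atom-transfer radical cyclisation under neutral conditions (Et3B, air, benzene, rt) closes ring B 6-endo to dimethyl (3S,3aR,7aS)-7-bromo-3,7-dimethyl-3-[(triethylsilyl)oxy]octahydro-5H-indene-5,5-dicarboxylate F3 as a mixture of bromide epimers. AgOAc in AcOH at rt ionises either epimer to the same tertiary cation, which the syn-axial ester captures to give 11 with loss of methyl acetate.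

Step 6. The dianion may attack the methyl ester first instead of the lactone carbonyl, which would erode the spiro configuration, or the sequence may stall at the open-chain stage. The fallback sets out from 11 and comes back at 15, and fixes the connectivity by tethering. LiI in refluxing pyridine cleaves only the methyl ester (attack at O–CH3; the lactone alkyl carbon is tertiary) to the lactone carboxylic acid corresponding to 11, F4. 1-Chloro-N,N,2-trimethylprop-1-en-1-amine (CH2Cl2, 0 °C) converts it to the acid chloride of that acid, F5. C-acylation of 12 at its central carbon (MgCl2, pyridine, CH2Cl2, 0 °C → rt) gives the enolised triacylmethane 3-acyl-5-methylhexane-2,4-dione F6, whose acyl group is the tricyclic lactone carbonyl unit. Lithium diisopropylamide (3.5 equiv, THF, −78 → 0 °C) deprotonates the acetyl CH3, which attacks the lactone carbonyl intramolecularly (Dieckmann-type closure with lactone opening) to give 15.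

Further compounds
F1 | step 2 | trimethyl{[(3S)-3-(prop-1-en-2-yl)cyclopent-1-en-1-yl]oxy}silane | C[Si](C)(C)OC1=C[C@H](CC1)C(C)=C
F2 | step 5 | dimethyl 2-bromo-2-{[(1R,2S,5S)-2-methyl-5-(prop-1-en-2-yl)-2-[(triethylsilyl)oxy]cyclopentyl]methyl}propanedioate | COC(=O)C(Br)(C(=O)OC)C[C@@H]1[C@H](CC[C@]1(C)O[Si](CC)(CC)CC)C(C)=C
F3 | step 5 | dimethyl (3S,3aR,7aS)-7-bromo-3,7-dimethyl-3-[(triethylsilyl)oxy]octahydro-5H-indene-5,5-dicarboxylate (both bromide epimers) | COC(=O)C1(C(=O)OC)C[C@@H]2[C@H](CC[C@]2(C)O[Si](CC)(CC)CC)C(C)(Br)C1
F4 | step 6 | lactone carboxylic acid corresponding to methyl ester 11 | O=C1O[C@]2(C)C[C@@]1(C(=O)O)C[C@@H]3[C@@H]2CC[C@]3(C)O[Si](CC)(CC)CC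
F5 | step 6 | acid chloride of F4 | O=C1O[C@]2(C)C[C@@]1(C(=O)Cl)C[C@@H]3[C@@H]2CC[C@]3(C)O[Si](CC)(CC)CC
F6 | step 6 | 3-acyl-5-methylhexane-2,4-dione whose acyl group is the lactone carbonyl unit of F5 (enolised triacylmethane) | O=C1O[C@]2(C)C[C@@]1(C(=O)C(C(C)=O)C(=O)C(C)C)C[C@@H]3[C@@H]2CC[C@]3(C)O[Si](CC)(CC)CC
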